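The readings come from a simulation on assumed constants, noise included.

Do not read the falling rate of the violet run as free monomer simply thinning out. Between the last two stretches of the violet run, the rate goes from 4.52 mM min⁻¹ to 2.71 mM min⁻¹, a factor of 1.67, which is more than the factor of 1.20 in mean free monomer. Draw a line through those two points: its slope is 0.0205 min⁻¹, and it reaches zero rate at 0.307 M. Call this the floor of free monomer, the level at which the net rate stops (the equilibrium monomer concentration). It is a loose reading, built from differences of readings each good to 0.5 percentage points.

| flask | free monomer | initiator | impurity | remark | time |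
|---|---|---|---|---|---|
| teal | 0.51 M | 45 mM | 10 mM | run made earlier |  |
| grey | 0.51 M | 45 mM | 22 mM | run made earlier |  |
| violet | 0.77 M | 45 mM | 15 mM | run made earlier |  |
| flask | 0.51 M | 45 mM | 15 mM |  | 80 min |

- teal (time / min: monomer in chains / %, free monomer / %): 6.00: 11.7, 90.0; 10.0: 13.4, 87.1; 15.0: 15.5, 83.5; 25.0: 20.7, 78.9; 30.0: 23.5, 76.1; 50.0: 29.8, 69.7; 80.0: 36.0, 63.6
- grey (time / min: monomer in chains / %, free monomer / %): 6.00: 9.2, 91.4; 10.0: 10.7, 88.8; 15.0: 13.8, 86.4; 25.0: 18.0, 81.8; 30.0: 19.4, 79.7; 50.0: 27.1, 74.2; 80.0: 33.3, 67.5
- violet (time / min: monomer in chains / %, free monomer / %): 6.00: 11.0, 89.1; 12.0: 17.0, 83.9; 25.0: 26.6, 72.9; 40.0: 35.6, 64.1; 80.0: 50.1, 50.0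

(each reading ± 0.5 percentage points)

- average number of monomer units in a chain (chains begun, living or dead) at 80 min
- part of the free monomer that has reacted at 80 min

- the average divides the monomer in chains by the number of chains begun, living and dead together
- the earlier runs do not show the number of chains; that part of a forecast is a guess

Carry that slope to the flask, whose initiator and impurity charges match violet's. Let impurity take its equal of initiator, and let the remaining 30.0 mM each take one free monomer. The slow stretch of the flask then opens 0.173 M above the floor, at 3.55 mM min⁻¹. Treat the shrinking excess as the one slowing, pseudo-first-order, so that over 80 min the rate falls by a factor of 5.14. For the flask my reckoning gives 33.3 % reacted and an average chain of 5.66. The forecast stands higher on both, at 34.8 % and 5.8, holding that “impurity seems to destroy initiator about one for one”.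

The flask gives 34.5 % reacted and an average chain of 5.27, so the forecast stands. A run would prove it wrong by showing a chain average further below it: with the other charges held, 52.2 mM of initiator moves the chain average of the flask by 0.527. Left until 800 min, the flask reaches 43.0 % reacted, where the floor as read from the violet run gives 39.9 %.

    free monomer + living end → monomer in chains + living end, rate k1*[living end]*[free monomer] (k = 0.550 L mol⁻¹ min⁻¹)
    initiator + impurity → spent initiator A (k = 59.0 L mol⁻¹ min⁻¹)
    monomer in chains + living end → free monomer + living end, rate k3*[living end] as long as [monomer in chains] is above zero (k = 0.160 min⁻¹)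
    initiator → spent initiator B (k = 0.0520 min⁻¹)
    free monomer + initiator → living end + monomer in chains (k = 3.30 L mol⁻¹ min⁻¹)

For a neighbour flask charged with 1.3 M of free monomer, the same floor, slope and 30.0 mM give 62.0 % reacted. The computed flask gives 63.7 %.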